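## Assumptions
(i) The BINAP enantiomer used in Step 3 is the one that gives the (R)-acid **5**; this is to be confirmed by chiral HPLC on a pilot run. (ii) The benzylic carbinol centre in **15** is destroyed in Step 13, so it is left undefined.

## Target check
The target is (2R,3S)-2-(4-hydroxy-3,5-dimethoxybenzyl)-4-(4-hydroxy-3-methoxyphenyl)-3-methylbutyl acetate. It has an acyclic 1,4-diarylbutane skeleton:
- Ar(guaiacyl)–CH2–C8H(CH3)–C8'H(CH2OAc)–CH2–Ar(syringyl).
- C8 (bearing CH3) is S, and C8' (bearing CH2OAc) is R.
- The route's trans-3-methyl-4-(arylmethyl)-γ-butyrolactone **9** has the 3R,4R configuration. Its SMILES maps onto the target centres by neighbour-order permutation: C4 becomes C8' (R) and C3 becomes C8 (S). The change in CIP label at C8 comes only from the change in substituent priorities.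

## Retrosynthetic overview
1. Target ⇒ lipase (hydrolase) chemoselective acetylation of the primary OH of diphenol alcohol **16**, with both phenols free ⇒ global hydrogenolysis of the benzyl ethers and the benzylic C–O bond of **15**.
2. **15** ⇐ aryl Grignard addition to Weinreb amide **11**, which comes from Weinreb opening of the trans-3-methyl-4-(arylmethyl)lactone **9**. The lactone is the only ring made and opened; both arenes are preformed.
3. C8' is set first by Ru-BINAP asymmetric hydrogenation of the Stobbe half-ester **4**. C8 is then set by trans-selective lactone-enolate methylation, controlled by C8'.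

## Forward route

**Step 1**
Reactants: 1, syringaldehyde (4-hydroxy-3,5-dimethoxybenzaldehyde)
Product: 2, 4-(benzyloxy)-3,5-dimethoxybenzaldehyde
Conditions: BnBr, K2CO3, DMF, 60 °C
Reagents that add atoms: benzyl bromide, BrCc1ccccc1
Why: Williamson O-benzylation masks the phenol as a benzyl ether that survives the later base, Grignard and hydride steps and is removed in Step 13.

**Step 2**
Reactants: 2; 3, diethyl succinate
Product: 4, (E)-4-[4-(benzyloxy)-3,5-dimethoxyphenyl]-3-(ethoxycarbonyl)but-3-enoic acid
Conditions: KOtBu, tBuOH, reflux; then aq. HCl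
Reagents that add atoms: none
Why: Stobbe condensation (aldol, γ-lactonisation, E1cB ring opening) gives the (E)-arylidene half-ester with a free CH2CO2H and a conjugated ethyl ester, the chelating substrate for directed asymmetric hydrogenation.

**Step 3**
Reactants: 4
Product: 5, (3R)-4-[4-(benzyloxy)-3,5-dimethoxyphenyl]-3-(ethoxycarbonyl)butanoic acid
Conditions: H2 (50 bar), Ru(OAc)2[(S)-BINAP] (1 mol%), MeOH, 50 °C
Reagents that add atoms: none
Why: Ru-BINAP asymmetric hydrogenation, directed by carboxylate and ester chelation, delivers H2 to one alkene face and sets C8' as R; recrystallisation of **5** or of lactone **8** upgrades the ee.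

**Step 4**
Reactants: 5
Product: 6, 1-ethyl 4-tert-butyl (2R)-2-{[4-(benzyloxy)-3,5-dimethoxyphenyl]methyl}butanedioate
Conditions: Boc2O, DMAP (cat.), tBuOH, THF, rt
Reagents that add atoms: tert-butanol, CC(C)(C)O
Why: DMAP-catalysed Boc2O activation converts the free acid into a mixed anhydride (lost as CO2 and tBuOH), which tBuOH traps as the tert-butyl ester (Takeda-type esterification); this differentiates the two carbonyls, and the stereocentre, which is not α to the activated carbonyl, is untouched.

**Step 5**
Reactants: 6
Product: 7, tert-butyl (3R)-3-{[4-(benzyloxy)-3,5-dimethoxyphenyl]methyl}-4-hydroxybutanoate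
Conditions: LiBH4, MeOH (cat.), THF, 0 °C → rt
Reagents that add atoms: none
Why: LiBH4 reduces the ethyl ester but not the hindered tert-butyl ester, so the carbonyl on the branched carbon becomes CH2OH (C9'); these non-enolising conditions leave the stereocentre intact.

**Step 6**
Reactants: 7
Product: 8, (4R)-4-{[4-(benzyloxy)-3,5-dimethoxyphenyl]methyl}oxolan-2-one
Conditions: TsOH·H2O (cat.), PhMe, 60 °C
Reagents that add atoms: none
Why: acid-catalysed loss of the tert-butyl group gives the hydroxy acid, which lactonises intramolecularly (Fischer-type) to the γ-butyrolactone, the rigid template for trans-selective α-alkylation; C4 is not epimerisable.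

**Step 7**
Reactants: 8
Product: 9, (3R,4R)-4-{[4-(benzyloxy)-3,5-dimethoxyphenyl]methyl}-3-methyloxolan-2-one
Conditions: LDA, THF, −78 °C; then MeI, −78 → −30 °C
Reagents that add atoms: methyl iodide, CI
Why: lactone-enolate alkylation occurs anti to the C4 arylmethyl group, giving the 3,4-trans lactone (3R,4R), which corresponds to 8S,8'R in the target; any cis isomer is removed by chromatography.

**Step 8**
Reactants: 9
Product: 10, (2R,3R)-4-[4-(benzyloxy)-3,5-dimethoxyphenyl]-3-(hydroxymethyl)-N-methoxy-N,2-dimethylbutanamide
Conditions: MeNHOMe·HCl, AlMe3, CH2Cl2, 0 °C → rt; Rochelle salt work-up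
Reagents that add atoms: N,O-dimethylhydroxylamine, CNOC
Why: the aluminium amide (Weinreb aminolysis) opens the lactone, turning the carbonyl (future C7) into a Weinreb amide and leaving C9' as a free CH2OH; no stereocentre is touched.

**Step 9**
Reactants: 10
Product: 11, (2R,3R)-3-[(benzyloxy)methyl]-4-[4-(benzyloxy)-3,5-dimethoxyphenyl]-N-methoxy-N,2-dimethylbutanamide
Conditions: BnBr, Ag2O, CH2Cl2, 40 °C, dark
Reagents that add atoms: benzyl bromide, BrCc1ccccc1
Why: neutral silver(I)-promoted O-benzylation avoids alkoxide re-lactonisation and α-epimerisation, and gives a Grignard-stable ether that is removed with the other benzyl groups later.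

**Step 10**
Reactants: 12, 4-bromo-2-methoxyphenol
Product: 13, 1-(benzyloxy)-4-bromo-2-methoxybenzene
Conditions: BnBr, K2CO3, DMF, rt
Reagents that add atoms: benzyl bromide, BrCc1ccccc1
Why: Williamson etherification gives the protected aryl bromide for the guaiacyl Grignard reagent (independent branch).

**Step 11**
Reactants: 11; 13
Product: 14, (2R,3R)-3-[(benzyloxy)methyl]-1-[4-(benzyloxy)-3-methoxyphenyl]-4-[4-(benzyloxy)-3,5-dimethoxyphenyl]-2-methylbutan-1-one
Conditions: (i) 13, Mg, I2 (cat.), THF, 50 °C, giving ArMgBr; (ii) add 11 (2.5 equiv ArMgBr), THF, 0 °C → rt; sat. aq. NH4Cl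
Reagents that add atoms: none (the aryl group comes from 13)
Why: Weinreb ketone synthesis; the chelated tetrahedral intermediate stops at the ketone, so the C7–aryl bond forms without over-addition, and the mild quench preserves the α-stereocentre.

**Step 12**
Reactants: 14
Product: 15, (2R,3R)-3-[(benzyloxy)methyl]-1-[4-(benzyloxy)-3-methoxyphenyl]-4-[4-(benzyloxy)-3,5-dimethoxyphenyl]-2-methylbutan-1-ol (mixture of C1 epimers)
Conditions: NaBH4, MeOH–THF, 0 °C
Reagents that add atoms: none
Why: NaBH4 reduction of the aryl ketone removes the α-epimerisable carbonyl and gives a benzylic alcohol that hydrogenolyses cleanly, so the new carbinol centre is simply discarded in Step 13.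

**Step 13**
Reactants: 15
Product: 16, (2R,3S)-2-[(4-hydroxy-3,5-dimethoxyphenyl)methyl]-4-(4-hydroxy-3-methoxyphenyl)-3-methylbutan-1-ol
Conditions: H2 (1–3 atm), 10% Pd/C, EtOH–EtOAc, rt
Reagents that add atoms: none
Why: Pd-catalysed hydrogenolysis cleaves the three benzyl ethers and the electron-rich benzylic C–OH (C7 becomes CH2); C8 and C8' are neither benzylic nor α to a heteroatom or carbonyl, so they are retained.

**Step 14**
Reactants: 16
Product: 17, (2R,3S)-2-[(4-hydroxy-3,5-dimethoxyphenyl)methyl]-4-(4-hydroxy-3-methoxyphenyl)-3-methylbutyl acetate (target)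
Conditions: Novozym 435 (immobilised Candida antarctica lipase B, a hydrolase), vinyl acetate, MTBE, 30 °C
Reagents that add atoms: vinyl acetate, C=COC(C)=O
Why: lipase-catalysed transesterification through an acyl-enzyme acetylates the primary aliphatic OH and leaves both phenols untouched, so no phenol protection is needed, and the neutral mild conditions cannot epimerise the stereocentres.

## Compound list
1 | syringaldehyde | COc1cc(C=O)cc(OC)c1O | starting material
2 | 4-(benzyloxy)-3,5-dimethoxybenzaldehyde | COc1cc(C=O)cc(OC)c1OCc1ccccc1 | intermediate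
3 | diethyl succinate | CCOC(=O)CCC(=O)OCC | starting material
4 | (E)-Stobbe half-ester | CCOC(=O)/C(=C/c1cc(OC)c(OCc2ccccc2)c(OC)c1)CC(=O)O | intermediate
5 | (3R)-4-aryl-3-(ethoxycarbonyl)butanoic acid | OC(=O)C[C@@H](Cc1cc(OC)c(OCc2ccccc2)c(OC)c1)C(=O)OCC | intermediate
6 | 1-ethyl 4-tert-butyl (2R)-2-(arylmethyl)succinate | CC(C)(C)OC(=O)C[C@@H](Cc1cc(OC)c(OCc2ccccc2)c(OC)c1)C(=O)OCC | intermediate
7 | tert-butyl (3R)-4-hydroxy-3-(arylmethyl)butanoate | CC(C)(C)OC(=O)C[C@@H](Cc1cc(OC)c(OCc2ccccc2)c(OC)c1)CO | intermediate
8 | (4R)-4-(arylmethyl)oxolan-2-one | O=C1C[C@@H](Cc2cc(OC)c(OCc3ccccc3)c(OC)c2)CO1 | intermediate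
9 | (3R,4R)-4-(arylmethyl)-3-methyloxolan-2-one | C[C@H]1C(=O)OC[C@@H]1Cc1cc(OC)c(OCc2ccccc2)c(OC)c1 | intermediate
10 | hydroxy Weinreb amide | C[C@@H](C(=O)N(C)OC)[C@H](CO)Cc1cc(OC)c(OCc2ccccc2)c(OC)c1 | intermediate
11 | benzyl-protected Weinreb amide | C[C@@H](C(=O)N(C)OC)[C@H](COCc1ccccc1)Cc1cc(OC)c(OCc2ccccc2)c(OC)c1 | intermediate
12 | 4-bromo-2-methoxyphenol | COc1cc(Br)ccc1O | starting material
13 | 1-(benzyloxy)-4-bromo-2-methoxybenzene | COc1cc(Br)ccc1OCc1ccccc1 | intermediate
14 | tri-O-benzyl aryl ketone | C[C@@H](C(=O)c1ccc(OCc2ccccc2)c(OC)c1)[C@H](COCc1ccccc1)Cc1cc(OC)c(OCc2ccccc2)c(OC)c1 | intermediate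
15 | benzylic alcohol (C1 epimers) | C[C@@H](C(O)c1ccc(OCc2ccccc2)c(OC)c1)[C@H](COCc1ccccc1)Cc1cc(OC)c(OCc2ccccc2)c(OC)c1 | intermediate
16 | (2R,3S)-diphenol alcohol | C[C@@H](Cc1ccc(O)c(OC)c1)[C@H](CO)Cc1cc(OC)c(O)c(OC)c1 | intermediate
17 | target acetate | COc1cc(C[C@H](C)[C@H](COC(C)=O)Cc2cc(OC)c(O)c(OC)c2)ccc1O | target

## Totals
- Total steps: 14 (13 on the main line plus the one-step aryl bromide branch, Step 10).
- Longest linear sequence: 13 steps (Steps 1–9, then 11–14).

## Three steps most likely to fail
1. **Step 3, asymmetric hydrogenation (ee or conversion with this β,γ-unsaturated acid).** Fallback: hydrogenate 4 over Pd/C to racemic 5, then resolve classically as the 1-phenylethylamine salt (amine of the appropriate handedness to give the (R)-acid) and recrystallise.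
2. **Step 13, four-fold hydrogenolysis (incomplete benzylic C–O cleavage, or acid-promoted 2-aryltetrahydrofuran formation once the primary OH is freed).** Fallback: deoxygenate ketone 14 directly with Et3SiH/TFA at 0 °C, with pentamethylbenzene as a cation scavenger, then remove all benzyl groups by H2/Pd-C.
3. **Step 14, lipase rate or chemoselectivity on the β-branched primary alcohol in the presence of two phenols.** Fallback: peracetylate 16 (Ac2O, pyridine), then cleave the aryl acetates selectively (NH4OAc, aq. MeOH), which are far more labile than the primary alkyl acetate.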